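The central cyclohexene (C1 quaternary carbon with methyl and the styryl arm, C2 and C3 methylenes, C4=C5 alkene with methyl on C4, C6 aryl-bearing methine) is cut at C3–C4, where a ring methylene meets the methyl-bearing sp2 carbon. In one pot a vinyl group on C1 is hydroborated at its terminus (C3) and the B-alkyl group is cross-coupled with a (Z)-2-iodopropenyl group on C6, which closes the ring, locks the alkene at C4–C5 and leaves both stereocentres untouched. The precursor is an acyclic 1,5-diene whose C1 and C6 come from an enantioselective Ireland–Claisen rearrangement; both coumarins are annulated at the end from 2,6-dimethoxyphenyl groups.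

Key step: step 9

Assumption 1: the arylacetate 6 is taken to enolise to the Z(O)-enolate (aryl cis to the O–B oxygen), as arylacetic esters generally do; with that enolate the chair transition state gives the required C1/C6 relationship only from the Z allylic alcohol 4, whereas the E isomer would give the C1 epimer.
Assumption 2: the facial sense of the (S,S)-diazaborolidine in step 5 is assigned by analogy with simple allyl esters; the (R,R) antipode, equally accessible, would be used instead if the acid formed proved to be the mirror image of 8.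
Assumption 3: the C1 hydroxymethyl group is carried as a tert-butyldiphenylsilyl ether, so that its removal needs only fluoride and no oxidant near the benzylic and allylic C6–H or the electron-rich arenes.

Step 1
Reactants: 1 tert-butyl(diphenyl)(prop-2-yn-1-yloxy)silane
Product: 2 ethyl 4-[(tert-butyldiphenylsilyl)oxy]but-2-ynoate
Conditions: n-BuLi, THF, −78 °C; ClCO2Et, −78 → 0 °C
Reagents that add atoms: ethyl chloroformate, CCOC(Cl)=O
Why: C-acylation of the lithium acetylide with a chloroformate is the standard entry to 4-silyloxy-2-ynoates, and the silyl ether is inert to n-BuLi at −78 °C.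

Step 2
Reactants: 2 ethyl 4-[(tert-butyldiphenylsilyl)oxy]but-2-ynoate
Product: 3 ethyl (2Z)-4-[(tert-butyldiphenylsilyl)oxy]-3-methylbut-2-enoate
Conditions: Me2CuLi (from MeLi and CuI), Et2O/THF, −78 °C; NH4Cl (aq MeOH) quench at −78 °C
Reagents that add atoms: lithium dimethylcuprate, [Li+].C[Cu-]C
Why: Conjugate addition of the cuprate to the ynoate is a syn-carbocupration, so protonation of the alkenylcuprate at −78 °C leaves the new methyl cis to H and the silyloxymethyl group cis to the ester, which is the Z-enoate.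

Step 3
Reactants: 3 ethyl (2Z)-4-[(tert-butyldiphenylsilyl)oxy]-3-methylbut-2-enoate
Product: 4 (2Z)-4-[(tert-butyldiphenylsilyl)oxy]-3-methylbut-2-en-1-ol
Conditions: i-Bu2AlH, CH2Cl2, −78 °C; aq potassium sodium tartrate
Reagents that add atoms: none
Why: 1,2-Reduction of the enoate with i-Bu2AlH gives the allylic alcohol without disturbing the alkene geometry or the bulky silyl ether, which resists O-to-O migration.

Step 4
Reactants: 4 (2Z)-4-[(tert-butyldiphenylsilyl)oxy]-3-methylbut-2-en-1-ol; 5 (2,6-dimethoxyphenyl)acetic acid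
Product: 6 (2Z)-4-[(tert-butyldiphenylsilyl)oxy]-3-methylbut-2-en-1-yl (2,6-dimethoxyphenyl)acetate
Conditions: DCC, DMAP (cat.), CH2Cl2, 0 °C → rt
Reagents that add atoms: none
Why: Steglich esterification joins the primary allylic alcohol and the arylacetic acid under neutral conditions that leave the Z-alkene and the silyl ether alone.

Step 5
Reactants: 6 (2Z)-4-[(tert-butyldiphenylsilyl)oxy]-3-methylbut-2-en-1-yl (2,6-dimethoxyphenyl)acetate
Product: 8 (2R,3S)-3-{[(tert-butyldiphenylsilyl)oxy]methyl}-2-(2,6-dimethoxyphenyl)-3-methylpent-4-enoic acid, via boron ketene acetal 7 (not isolated)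
Conditions: (S,S)-2-bromo-4,5-diphenyl-1,3-bis{[3,5-bis(trifluoromethyl)phenyl]sulfonyl}-1,3,2-diazaborolidine [made from the (S,S)-bis-sulfonamide and BBr3 in CH2Cl2, volatiles removed], i-Pr2NEt, CH2Cl2, −78 °C; then −20 → 4 °C, several days; aq work-up
Reagents that add atoms: none
Why: Enantioselective Ireland–Claisen rearrangement: soft enolisation gives the Z(O)-boron ketene acetal 7, which rearranges through a chair transition state with the aryl group pseudo-equatorial and the silyloxymethyl arm of the Z-alkene pseudo-axial, so C6 and the quaternary C1 are created together with aryl and CH2OSi in the relationship that becomes cis on the ring, while the C2-symmetric diazaborolidine shields one enolate face and sets the absolute configuration.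

Step 6
Reactants: 8 (2R,3S)-3-{[(tert-butyldiphenylsilyl)oxy]methyl}-2-(2,6-dimethoxyphenyl)-3-methylpent-4-enoic acid
Product: 9 (2R,3S)-3-{[(tert-butyldiphenylsilyl)oxy]methyl}-2-(2,6-dimethoxyphenyl)-3-methylpent-4-en-1-ol
Conditions: LiAlH4, THF, 0 °C → rt
Reagents that add atoms: none
Why: Hydride reduction of the carboxylic acid with LiAlH4 gives the primary alcohol; the terminal alkene and the tert-butyldiphenylsilyl ether are inert and neither stereocentre is involved.

Step 7
Reactants: 9 (2R,3S)-3-{[(tert-butyldiphenylsilyl)oxy]methyl}-2-(2,6-dimethoxyphenyl)-3-methylpent-4-en-1-ol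
Product: 10 (2R,3S)-3-{[(tert-butyldiphenylsilyl)oxy]methyl}-2-(2,6-dimethoxyphenyl)-3-methylpent-4-enal
Conditions: DMP, NaHCO3, CH2Cl2, 0 °C → rt; used at once
Reagents that add atoms: none
Why: Dess–Martin oxidation under bicarbonate buffer gives the α-aryl aldehyde without acid or base strong enough to epimerise C6, whose enolisation is further slowed by the twisted 2,6-disubstituted arene and the quaternary neighbour.

Step 8
Reactants: 10 (2R,3S)-3-{[(tert-butyldiphenylsilyl)oxy]methyl}-2-(2,6-dimethoxyphenyl)-3-methylpent-4-enal; 11 ethyltriphenylphosphonium iodide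
Product: 14 2-[(3S,4R,5Z)-3-{[(tert-butyldiphenylsilyl)oxy]methyl}-6-iodo-3-methylhepta-1,5-dien-4-yl]-1,3-dimethoxybenzene, via iodoethylphosphonium iodide 12 (not isolated), via iodoethylidene ylide 13 (not isolated)
Conditions: 11, n-BuLi, THF, rt; I2, −78 °C; NaN(SiMe3)2, −78 → −20 °C; then 10, −78 °C → rt
Reagents that add atoms: iodine, [I][I]
Why: Stork–Zhao variant of the Wittig reaction: the non-stabilised α-iodoethylidene ylide 13 adds to the aldehyde at −78 °C under kinetic control and should give the trisubstituted iodoalkene with iodine cis to the C6 substituent (Z), fast enough at low temperature that C6 is not epimerised.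

Step 9
Reactants: 14 2-[(3S,4R,5Z)-3-{[(tert-butyldiphenylsilyl)oxy]methyl}-6-iodo-3-methylhepta-1,5-dien-4-yl]-1,3-dimethoxybenzene
Product: 16 tert-butyl{[(1S,2R)-2-(2,6-dimethoxyphenyl)-1,4-dimethylcyclohex-3-en-1-yl]methoxy}diphenylsilane, via B-alkyl-9-BBN adduct 15 (not isolated)
Conditions: 9-BBN-H, THF, 0 °C → rt; then PdCl2(dppf) (cat.), AsPh3, aq Cs2CO3, DMF/THF, degassed, ca. 0.01 M, rt → 50 °C
Reagents that add atoms: none
Why: 9-BBN-H adds anti-Markovnikov to the monosubstituted C1 vinyl group only, placing boron on C3 in 15; zerovalent palladium generated from PdCl2(dppf) then inserts into the C4–I bond with retention of the Z geometry, the base-activated borate transfers the primary C3 alkyl group to divalent palladium, and reductive elimination forms C3–C4. The closest known reaction type is the one-pot hydroboration and intramolecular B-alkyl Suzuki–Miyaura coupling of haloalkenes carrying a terminal alkene, which gives five- and six-membered cycloalkenes. The six-membered ring closes by C(sp3)–C(sp2) reductive elimination from a seven-membered palladacycle, with C4 and C5 both ending inside the ring as an endocyclic alkene. No stereocentre is created: C1 and C6 are carried through unchanged, and the Z-iodoalkene, which holds C6 and the incoming C3 cis across C4=C5, is the geometric element on which closure depends. The step needs chemoselective hydroboration (secured by the steric demand of 9-BBN and the inert trisubstituted iodoalkene), cyclisation over intermolecular coupling (quaternary C1 and dilution) and coupling faster than β-hydride elimination of the alkylpalladium (wide-bite-angle dppf with AsPh3).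

Step 10
Reactants: 16 tert-butyl{[(1S,2R)-2-(2,6-dimethoxyphenyl)-1,4-dimethylcyclohex-3-en-1-yl]methoxy}diphenylsilane
Product: 17 [(1S,2R)-2-(2,6-dimethoxyphenyl)-1,4-dimethylcyclohex-3-en-1-yl]methanol
Conditions: TBAF, THF, rt → 45 °C
Reagents that add atoms: none
Why: Fluoride-mediated desilylation frees the neopentyl-type primary alcohol, and nothing else in the molecule is fluoride-sensitive.

Step 11
Reactants: 17 [(1S,2R)-2-(2,6-dimethoxyphenyl)-1,4-dimethylcyclohex-3-en-1-yl]methanol
Product: 18 (1S,2S)-2-(2,6-dimethoxyphenyl)-1,4-dimethylcyclohex-3-ene-1-carbaldehyde (formyl and aryl cis; the C2 descriptor changes only through ligand priority)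
Conditions: DMP, NaHCO3, CH2Cl2, rt
Reagents that add atoms: none
Why: Dess–Martin oxidation gives an aldehyde whose α-carbon is quaternary, so it can neither enolise nor epimerise.

Step 12
Reactants: 19 (2,6-dimethoxyphenyl)methanol
Product: 20 diethyl [(2,6-dimethoxyphenyl)methyl]phosphonate
Conditions: P(OEt)3, ZnI2, toluene, reflux
Reagents that add atoms: triethyl phosphite, CCOP(OCC)OCC
Why: ZnI2-promoted ionisation of the electron-rich benzylic alcohol, capture by the phosphite and Michaelis–Arbuzov collapse give the benzylphosphonate in one operation.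

Step 13
Reactants: 18 (1S,2S)-2-(2,6-dimethoxyphenyl)-1,4-dimethylcyclohex-3-ene-1-carbaldehyde; 20 diethyl [(2,6-dimethoxyphenyl)methyl]phosphonate
Product: 21 2-[(1R,6R)-6-[(E)-2-(2,6-dimethoxyphenyl)ethenyl]-3,6-dimethylcyclohex-2-en-1-yl]-1,3-dimethoxybenzene
Conditions: 20, NaH, THF/DMF, 0 °C → rt; then 18, rt → 50 °C
Reagents that add atoms: none
Why: Horner–Wadsworth–Emmons olefination of the non-enolisable aldehyde with the preformed phosphonate anion (no excess base, so C6–H is not deprotonated) should give the E-styrene, the normal outcome for benzylphosphonate carbanions and reinforced here by the quaternary neighbour.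

Step 14
Reactants: 21 2-[(1R,6R)-6-[(E)-2-(2,6-dimethoxyphenyl)ethenyl]-3,6-dimethylcyclohex-2-en-1-yl]-1,3-dimethoxybenzene
Product: 22 2-[(E)-2-[(1R,2R)-2-(2-hydroxy-6-methoxyphenyl)-1,4-dimethylcyclohex-3-en-1-yl]ethenyl]-3-methoxyphenol
Conditions: NaSEt (excess), DMF, 140 °C; aq HCl to pH 5 at 0 °C
Reagents that add atoms: none
Why: Thiolate SN2 demethylation removes one methyl from each 2-substituted resorcinol dimethyl ether and then stops because the phenoxide formed deactivates the second methoxy group; the two methoxy groups of each arene are equivalent, so only one bis-phenol can form, and strong acid is avoided so the C6 phenol cannot add to the ring alkene.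

Step 15
Reactants: 22 2-[(E)-2-[(1R,2R)-2-(2-hydroxy-6-methoxyphenyl)-1,4-dimethylcyclohex-3-en-1-yl]ethenyl]-3-methoxyphenol
Product: 23 3-[(1R,6R)-6-[(E)-2-(3-formyl-2-hydroxy-6-methoxyphenyl)ethenyl]-3,6-dimethylcyclohex-2-en-1-yl]-2-hydroxy-4-methoxybenzaldehyde
Conditions: MgCl2, Et3N, (CH2O)n, MeCN, reflux
Reagents that add atoms: formaldehyde (as paraformaldehyde), C=O
Why: Magnesium-mediated ortho-formylation (Casnati–Skattebøl): each magnesium phenoxide directs formaldehyde to its only free ortho position, para to the remaining methoxy group, and a second formaldehyde oxidises the benzylic alkoxide to the aldehyde.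

Step 16
Reactants: 23 3-[(1R,6R)-6-[(E)-2-(3-formyl-2-hydroxy-6-methoxyphenyl)ethenyl]-3,6-dimethylcyclohex-2-en-1-yl]-2-hydroxy-4-methoxybenzaldehyde
Product: 25 7-methoxy-8-[(1R,6R)-6-[(E)-2-(7-methoxy-2-oxo-2H-chromen-8-yl)ethenyl]-3,6-dimethylcyclohex-2-en-1-yl]-2H-chromen-2-one, via bis(2-hydroxycinnamate) diester 24 (not isolated)
Conditions: Ph3P=CHCO2Et, PhNEt2, reflux
Reagents that add atoms: ethyl (triphenylphosphoranylidene)acetate, CCOC(=O)C=P(c1ccccc1)(c1ccccc1)c1ccccc1
Why: Wittig olefination of each salicylaldehyde with the stabilised ylide gives the 2-hydroxycinnamate 24, which at the reflux temperature of N,N-diethylaniline isomerises to the Z form and lactonises, the standard annulation for 8-substituted 7-methoxycoumarins; the stereocentres and both other alkenes are not involved.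

Compound list
1 | tert-butyl(diphenyl)(prop-2-yn-1-yloxy)silane | C#CCO[Si](c1ccccc1)(c1ccccc1)C(C)(C)C | starting material
2 | ethyl 4-[(tert-butyldiphenylsilyl)oxy]but-2-ynoate | CCOC(=O)C#CCO[Si](c1ccccc1)(c1ccccc1)C(C)(C)C | intermediate
3 | ethyl (2Z)-4-[(tert-butyldiphenylsilyl)oxy]-3-methylbut-2-enoate | CCOC(=O)/C=C(C)\CO[Si](c1ccccc1)(c1ccccc1)C(C)(C)C | intermediate
4 | (2Z)-4-[(tert-butyldiphenylsilyl)oxy]-3-methylbut-2-en-1-ol | OC/C=C(C)\CO[Si](c1ccccc1)(c1ccccc1)C(C)(C)C | intermediate
5 | (2,6-dimethoxyphenyl)acetic acid | OC(=O)Cc1c(OC)cccc1OC | starting material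
6 | (2Z)-4-[(tert-butyldiphenylsilyl)oxy]-3-methylbut-2-en-1-yl (2,6-dimethoxyphenyl)acetate | COc1cccc(OC)c1CC(=O)OC/C=C(C)\CO[Si](c1ccccc1)(c1ccccc1)C(C)(C)C | intermediate
7 | Z(O)-boron ketene acetal of 6 bearing the (S,S)-diazaborolidine on oxygen (aryl cis to O–B) | COc1cccc(OC)c1/C=C(\OB1N(S(=O)(=O)c2cc(cc(c2)C(F)(F)F)C(F)(F)F)[C@@H](c2ccccc2)[C@H](c2ccccc2)N1S(=O)(=O)c1cc(cc(c1)C(F)(F)F)C(F)(F)F)OC/C=C(C)\CO[Si](c1ccccc1)(c1ccccc1)C(C)(C)C | intermediate (not isolated)
8 | (2R,3S)-3-{[(tert-butyldiphenylsilyl)oxy]methyl}-2-(2,6-dimethoxyphenyl)-3-methylpent-4-enoic acid | CC(C)(C)[Si](c1ccccc1)(c1ccccc1)OC[C@@]([C@@H](C(O)=O)c1c(OC)cccc1OC)(C)C=C | intermediate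
9 | (2R,3S)-3-{[(tert-butyldiphenylsilyl)oxy]methyl}-2-(2,6-dimethoxyphenyl)-3-methylpent-4-en-1-ol | CC(C)(C)[Si](c1ccccc1)(c1ccccc1)OC[C@@]([C@@H](CO)c1c(OC)cccc1OC)(C)C=C | intermediate
10 | (2R,3S)-3-{[(tert-butyldiphenylsilyl)oxy]methyl}-2-(2,6-dimethoxyphenyl)-3-methylpent-4-enal | CC(C)(C)[Si](c1ccccc1)(c1ccccc1)OC[C@@]([C@@H](C=O)c1c(OC)cccc1OC)(C)C=C | intermediate
11 | ethyltriphenylphosphonium iodide | CC[P+](c1ccccc1)(c1ccccc1)c1ccccc1.[I-] | starting material
12 | (1-iodoethyl)triphenylphosphonium iodide | CC(I)[P+](c1ccccc1)(c1ccccc1)c1ccccc1.[I-] | intermediate (not isolated)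
13 | (1-iodoethylidene)triphenylphosphorane | CC(I)=P(c1ccccc1)(c1ccccc1)c1ccccc1 | intermediate (not isolated)
14 | 2-[(3S,4R,5Z)-3-{[(tert-butyldiphenylsilyl)oxy]methyl}-6-iodo-3-methylhepta-1,5-dien-4-yl]-1,3-dimethoxybenzene (key-step precursor: vinyl on C1, (Z)-2-iodopropenyl on C6) | CC(C)(C)[Si](c1ccccc1)(c1ccccc1)OC[C@@]([C@@H](/C=C(C)\I)c1c(OC)cccc1OC)(C)C=C | intermediate
15 | 9-[(3S,4R,5Z)-3-{[(tert-butyldiphenylsilyl)oxy]methyl}-4-(2,6-dimethoxyphenyl)-6-iodo-3-methylhept-5-en-1-yl]-9-borabicyclo[3.3.1]nonane | CC(C)(C)[Si](c1ccccc1)(c1ccccc1)OC[C@@]([C@@H](/C=C(C)\I)c1c(OC)cccc1OC)(C)CCB1C2CCCC1CCC2 | intermediate (not isolated)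
16 | tert-butyl{[(1S,2R)-2-(2,6-dimethoxyphenyl)-1,4-dimethylcyclohex-3-en-1-yl]methoxy}diphenylsilane (key-step product) | CC(C)(C)[Si](c1ccccc1)(c1ccccc1)OC[C@@]1(C)CCC(C)=C[C@H]1c1c(OC)cccc1OC | intermediate
17 | [(1S,2R)-2-(2,6-dimethoxyphenyl)-1,4-dimethylcyclohex-3-en-1-yl]methanol | OC[C@@]1(C)CCC(C)=C[C@H]1c1c(OC)cccc1OC | intermediate
18 | (1S,2S)-2-(2,6-dimethoxyphenyl)-1,4-dimethylcyclohex-3-ene-1-carbaldehyde (formyl cis to aryl) | O=C[C@@]1(C)CCC(C)=C[C@H]1c1c(OC)cccc1OC | intermediate
19 | (2,6-dimethoxyphenyl)methanol | OCc1c(OC)cccc1OC | starting material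
20 | diethyl [(2,6-dimethoxyphenyl)methyl]phosphonate | CCOP(=O)(Cc1c(OC)cccc1OC)OCC | intermediate
21 | 2-[(1R,6R)-6-[(E)-2-(2,6-dimethoxyphenyl)ethenyl]-3,6-dimethylcyclohex-2-en-1-yl]-1,3-dimethoxybenzene | COc1cccc(OC)c1/C=C/[C@@]1(C)CCC(C)=C[C@H]1c1c(OC)cccc1OC | intermediate
22 | 2-[(E)-2-[(1R,2R)-2-(2-hydroxy-6-methoxyphenyl)-1,4-dimethylcyclohex-3-en-1-yl]ethenyl]-3-methoxyphenol | COc1cccc(O)c1/C=C/[C@@]1(C)CCC(C)=C[C@H]1c1c(OC)cccc1O | intermediate
23 | 3-[(1R,6R)-6-[(E)-2-(3-formyl-2-hydroxy-6-methoxyphenyl)ethenyl]-3,6-dimethylcyclohex-2-en-1-yl]-2-hydroxy-4-methoxybenzaldehyde | COc1ccc(C=O)c(O)c1/C=C/[C@@]1(C)CCC(C)=C[C@H]1c1c(OC)ccc(C=O)c1O | intermediate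
24 | bis(ethyl (E)-2-hydroxycinnamate) formed from 23 at both formyl groups | COc1ccc(/C=C/C(=O)OCC)c(O)c1/C=C/[C@@]1(C)CCC(C)=C[C@H]1c1c(OC)ccc(/C=C/C(=O)OCC)c1O | intermediate (not isolated)
25 | 7-methoxy-8-[(1R,6R)-6-[(E)-2-(7-methoxy-2-oxo-2H-chromen-8-yl)ethenyl]-3,6-dimethylcyclohex-2-en-1-yl]-2H-chromen-2-one (CNP0156435.1) | COc1ccc2ccc(=O)oc2c1/C=C/[C@@]1(C)CCC(C)=C[C@H]1c1c(OC)ccc2ccc(=O)oc12 | target

Total step count: 16
Longest linear sequence: 15 (steps 1–11 and 13–16; step 12 is a one-step branch)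

Steps most likely to fail

Step 9 (ring closure). Hydroboration of the neopentyl-type vinyl group may be slow, and β-hydride elimination or protodeboronation of the C3 alkyl–metal species may outrun reductive elimination, returning reduced or uncyclised material. The fallback sets out from 14 and comes back at 16, forming the same C3–C4 bond through an organozinc instead of an organoborane. Hydroboration of 14 with 9-BBN-H followed by NaBO3·4H2O oxidation should give the primary alcohol (3S,4R,5Z)-3-{[(tert-butyldiphenylsilyl)oxy]methyl}-4-(2,6-dimethoxyphenyl)-6-iodo-3-methylhept-5-en-1-ol F1. Treatment with I2, PPh3 and imidazole should convert it into the primary iodide tert-butyl{[(2S,3R,4Z)-3-(2,6-dimethoxyphenyl)-5-iodo-2-(2-iodoethyl)-2-methylhex-4-en-1-yl]oxy}diphenylsilane F2. Activated Zn with LiCl in THF inserts only into the C(sp3)–I bond to give the alkylzinc iodide F3, and Pd(PPh3)4 then closes the ring by intramolecular Negishi coupling with the Z-iodoalkene to give 16.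

Step 5 (asymmetric rearrangement). Soft enolisation of the hindered arylacetate by the boron bromide may be slow, and facial or enolate-geometry control may be incomplete. The fallback sets out from 6 and comes back at 8. KN(SiMe3)2 and Me3SiCl in THF at −78 °C should give the Z(O)-trimethylsilyl ketene acetal F4, which on warming undergoes the classical Ireland–Claisen rearrangement through the same chair; hydrolysis gives the racemic acid of the same relative configuration, rac-(2R*,3S*)-3-{[(tert-butyldiphenylsilyl)oxy]methyl}-2-(2,6-dimethoxyphenyl)-3-methylpent-4-enoic acid F5. Classical resolution by fractional crystallisation of the 1-phenylethylammonium salt of 8 F6 follows (the amine enantiomer is chosen so that its salt with 8 is the less soluble one), and acidification returns 8.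

Step 8 (iodo-olefination). Addition of the bulky ylide to the congested α-aryl aldehyde may be slow, letting base-mediated epimerisation at C6 or erosion of the Z selectivity compete. The fallback sets out from 10 and comes back at 16 and avoids any basic ylide. CBr4 and PPh3 in CH2Cl2 should give the 1,1-dibromoalkene 2-[(3S,4R)-6,6-dibromo-3-{[(tert-butyldiphenylsilyl)oxy]methyl}-3-methylhexa-1,5-dien-4-yl]-1,3-dimethoxybenzene F7. Palladium-catalysed trans-selective monomethylation with MeZnCl and PdCl2(DPEphos) replaces only the bromine trans to C6 and gives the (Z)-bromoalkene 2-[(3S,4R,5Z)-6-bromo-3-{[(tert-butyldiphenylsilyl)oxy]methyl}-3-methylhepta-1,5-dien-4-yl]-1,3-dimethoxybenzene F8. 9-BBN-H then gives the B-alkyl borane F9, which is cyclised with PdCl2(dppf) and aq Cs2CO3 as in step 9 to give 16.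

Further compounds
F1 | step 9 | (3S,4R,5Z)-3-{[(tert-butyldiphenylsilyl)oxy]methyl}-4-(2,6-dimethoxyphenyl)-6-iodo-3-methylhept-5-en-1-ol | CC(C)(C)[Si](c1ccccc1)(c1ccccc1)OC[C@@]([C@@H](/C=C(C)\I)c1c(OC)cccc1OC)(C)CCO
F2 | step 9 | tert-butyl{[(2S,3R,4Z)-3-(2,6-dimethoxyphenyl)-5-iodo-2-(2-iodoethyl)-2-methylhex-4-en-1-yl]oxy}diphenylsilane | CC(C)(C)[Si](c1ccccc1)(c1ccccc1)OC[C@@]([C@@H](/C=C(C)\I)c1c(OC)cccc1OC)(C)CCI
F3 | step 9 | alkylzinc iodide from F2 (zinc on the former C3 carbon) | CC(C)(C)[Si](c1ccccc1)(c1ccccc1)OC[C@@]([C@@H](/C=C(C)\I)c1c(OC)cccc1OC)(C)CC[Zn]I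
F4 | step 5 | Z(O)-trimethylsilyl ketene acetal of 6 | COc1cccc(OC)c1/C=C(\O[Si](C)(C)C)OC/C=C(C)\CO[Si](c1ccccc1)(c1ccccc1)C(C)(C)C
F5 | step 5 | rac-(2R*,3S*)-3-{[(tert-butyldiphenylsilyl)oxy]methyl}-2-(2,6-dimethoxyphenyl)-3-methylpent-4-enoic acid (racemate; one enantiomer drawn) | CC(C)(C)[Si](c1ccccc1)(c1ccccc1)OC[C@@]([C@@H](C(O)=O)c1c(OC)cccc1OC)(C)C=C
F6 | step 5 | 1-phenylethylammonium salt of 8 (enantiopure amine; its stereocentre left unspecified in the SMILES) | CC(C)(C)[Si](c1ccccc1)(c1ccccc1)OC[C@@]([C@@H](C([O-])=O)c1c(OC)cccc1OC)(C)C=C.CC([NH3+])c1ccccc1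
F7 | step 8 | 2-[(3S,4R)-6,6-dibromo-3-{[(tert-butyldiphenylsilyl)oxy]methyl}-3-methylhexa-1,5-dien-4-yl]-1,3-dimethoxybenzene | CC(C)(C)[Si](c1ccccc1)(c1ccccc1)OC[C@@]([C@@H](C=C(Br)Br)c1c(OC)cccc1OC)(C)C=C
F8 | step 8 | 2-[(3S,4R,5Z)-6-bromo-3-{[(tert-butyldiphenylsilyl)oxy]methyl}-3-methylhepta-1,5-dien-4-yl]-1,3-dimethoxybenzene | CC(C)(C)[Si](c1ccccc1)(c1ccccc1)OC[C@@]([C@@H](/C=C(C)\Br)c1c(OC)cccc1OC)(C)C=C
F9 | step 8 | 9-[(3S,4R,5Z)-6-bromo-3-{[(tert-butyldiphenylsilyl)oxy]methyl}-4-(2,6-dimethoxyphenyl)-3-methylhept-5-en-1-yl]-9-borabicyclo[3.3.1]nonane | CC(C)(C)[Si](c1ccccc1)(c1ccccc1)OC[C@@]([C@@H](/C=C(C)\Br)c1c(OC)cccc1OC)(C)CCB1C2CCCC1CCC2
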